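The runs stem from a simulated flask with constants of no real substance; noise was put on by code.

We start with an easy step of counting: one side product holds two units of substrate, and one of those units had already become target, so half of the side product's units are target that was made and then lost.

| flask | substrate | reagent | remark | time |
|---|---|---|---|---|
| south-west | 10 mM | 0.95 equiv | the very flask that is asked about, followed so far |  |
| south | 10 mM | 1.9 equiv | run made earlier |  |
| flask | 10 mM | 0.950 equiv |  | 5.0 min |

south-west run (percent of the substrate charged)

| time / s | isomer of the product / % | target / % |
|---|---|---|
| 10.0 | 25.5 | 10.9 |
| 20.0 | 38.1 | 13.8 |
| 40.0 | 46.3 | 16.0 |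
| 60.0 | 51.6 | 14.8 |

south run (percent of the substrate charged)

| time / min | isomer of the product / % | target / % |
|---|---|---|
| 0.667 | 59.1 | 26.1 |
| 2.00 | 60.7 | 26.4 |
| 3.00 | 60.9 | 25.7 |
| 5.00 | 60.7 | 27.2 |

(each reading ± 0.5 percentage points)

1. share of isomer of the product in isomer of the product plus target at 1.2 s
2. share of isomer of the product in isomer of the product plus target at 20 s
3. share of isomer of the product in isomer of the product plus target at 5.0 min

- percent here means substrate units held: one side product counts as two
- what may be going on: substrate <-> other conformer; substrate + reagent -> target; reagent + other conformer -> isomer of the product; substrate + target -> side product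

In the south run the readings stand level within their scatter from 2.00 min on, so we read what is missing at 5.00 min, 12.1% of the charge, as side product. The target lost there is then 6.05%, a correction smaller than the target made, 33.2%, and the isomer of the product reads 60.7%. These two amounts give the made share, the isomer of the product over the isomer plus all target ever made, a selectivity: 64.6%.

In our own reckoning for the south-west flask, the charge holds substrate and no other conformer, and the isomer of the product forms from the other conformer, so we expect the share at 1.2 s to stand below the made share, and we give no figure. The plain share, isomer of the product over isomer plus the target still held, counts no lost target in its denominator, and in the south-west flask it reads 77.7% at 60.0 s, more than the made share.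

The forecast gives 63% (from 42% to 76%), 73% and 79%, and says of the first that “the data do not reach that early”.

The flask gives 47.8%, 71.9% and 81.3%.

    substrate ⇌ other conformer (K = 0.770, k = 0.690 s⁻¹)
    substrate + reagent → target (k = 4.10 L mol⁻¹ s⁻¹)
    reagent + other conformer → isomer of the product (k = 12.0 L mol⁻¹ s⁻¹)
    substrate + target → side product (k = 7.00 L mol⁻¹ s⁻¹)

In the flask at 0.0113 min the other conformer was being made 7.85 times faster than used up, each step taken net. At 5.00 min this flask holds 56.7% isomer of the product, 13.1% target and 29.8% side product, a made share of 67.0%. The neighbour flask with 0.570 equiv of reagent holds at that same time 38.4%, 0.691% and 35.8% of these three, a made share of 67.4%, while its plain share stands at 98.2%.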